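**Plan**

Numbering: ring A = C1H2, C2(OH), C3(O-acyl), C4(Me), C5(Me), C10. Ring B = C5, C6=C7(OH), C8=O, C9=C10. The acyl chain is C1'–C8'.
Enabling feature: C7–C8(O)–C9–C10 of ring B, with C1 on C10, maps onto C3–C4(OMe)–C5–C6 and the 6-methyl group of 4-methoxy-6-methyl-2-pyranone. C5(Me)=C6H2 is an isopropenyl group four atoms (C1–C4) away from C10.
Cuts: the C3–O acyl bond; C7–O (diosphenol back to the 8-methoxy-7,9-diene); C5–C10 and C6–C7 together, with CO2 restored as the lactone bridge; C1–C2; C3–C4.
Forward: C3–C4 forms by a glyoxylate–ene reaction and C1–C2 by acylation of the lithiated pyranone. Rings A and B then close in one thermal operation, and the ester and the ring B oxygenation follow.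
Stereochemistry: C3 and C4 come from a catalyst-controlled anti ene reaction, C2 from Felkin–Anh reduction next to C3, C5 from the C4-controlled chair-like cycloaddition, and C6' from (S)-2-methylbutan-1-ol.

Key step: step 6

Remark: the C7 carbinol centre made in step 12 is erased in step 13, so it is drawn for attack anti to the C5 methyl without being relied on; the bridged cycloadduct of step 6 is drawn with the tether on the side of the lactone oxygen, and its bridgehead diastereomer would give the same diene.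

**Step 1**
Reactants: 1 ethyl glyoxylate (freshly cracked); 2 2-methyl-2-butene (excess)
Product: 3 ethyl (2R,3R)-2-hydroxy-3,4-dimethylpent-4-enoate
Conditions: [Cu((R,R)-t-Bu-box)](SbF6)2 (10 mol %), CH2Cl2, 0 °C → rt (t-Bu-box = 2,2'-(propane-2,2-diyl)bis(4-tert-butyl-4,5-dihydrooxazole))
Reagents that add atoms: none
Why: Catalytic asymmetric glyoxylate–ene (carbonyl-ene) reaction: the dicationic divalent copper bis(oxazoline) complex binds 1 through both carbonyl oxygens, the alkene attacks with its less substituted carbon while a geminal methyl gives up hydrogen (C3–C4 forms and the C5=C6 isopropenyl group appears), the ligand blocks one aldehyde face and sets (R)-C3, and the chelated glyoxylate is expected to react through the exo six-membered transition state that gives anti adducts with chelating Lewis acids, which sets (R)-C4.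

**Step 2**
Reactants: 3 ethyl (2R,3R)-2-hydroxy-3,4-dimethylpent-4-enoate
Product: 4 ethyl (2R,3R)-3,4-dimethyl-2-(triethylsilyloxy)pent-4-enoate
Conditions: Et3SiCl, imidazole, CH2Cl2, 0 °C → rt
Reagents that add atoms: chlorotriethylsilane, CC[Si](Cl)(CC)CC
Why: Standard silylation of a secondary alcohol that touches no stereocentre; the triethylsilyl ether is non-chelating (needed in step 4) and is the more fluoride-labile of the two silyl groups (needed in step 7).

**Step 3**
Reactants: 4 ethyl (2R,3R)-3,4-dimethyl-2-(triethylsilyloxy)pent-4-enoate; 5 4-methoxy-6-methyl-2H-pyran-2-one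
Product: 8 6-[(3R,4R)-4,5-dimethyl-2-oxo-3-(triethylsilyloxy)hex-5-en-1-yl]-4-methoxy-2H-pyran-2-one, via lithiated pyranone 6 (not isolated), via lithium enolate 7 (not isolated)
Conditions: 5 (2.2 equiv), LiN(i-Pr)2 (2.1 equiv), THF, −78 °C; then 4, −78 → −30 °C; aq. NH4Cl
Reagents that add atoms: none
Why: Claisen-type C-acylation of the vinylogous enolate obtained by deprotonating the 6-methyl group of 5, a known reaction of this pyranone with esters; the inductively activated alpha-silyloxy ester transfers its acyl group to form C1–C2, and a second equivalent of 6 turns the acidic product into enolate 7, which stops over-addition and keeps enolisation away from C3.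

**Step 4**
Reactants: 8 6-[(3R,4R)-4,5-dimethyl-2-oxo-3-(triethylsilyloxy)hex-5-en-1-yl]-4-methoxy-2H-pyran-2-one
Product: 9 6-[(2R,3R,4R)-2-hydroxy-4,5-dimethyl-3-(triethylsilyloxy)hex-5-en-1-yl]-4-methoxy-2H-pyran-2-one
Conditions: NaBH4, CeCl3·7H2O, MeOH, −78 °C
Reagents that add atoms: none
Why: Luche-type 1,2-reduction that leaves the electron-rich pyranone untouched; with the non-chelating silyloxy group perpendicular to the carbonyl (Felkin–Anh polar model) hydride attacks anti to C3–O past C3–H and gives the (2R) alcohol with the 2,3-syn diol pattern, whereas adding 6 to the corresponding aldehyde would follow the same model to the unwanted 2,3-anti epimer.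

**Step 5**
Reactants: 9 6-[(2R,3R,4R)-2-hydroxy-4,5-dimethyl-3-(triethylsilyloxy)hex-5-en-1-yl]-4-methoxy-2H-pyran-2-one
Product: 10 6-[(2R,3R,4R)-4,5-dimethyl-3-(triethylsilyloxy)-2-(triisopropylsilyloxy)hex-5-en-1-yl]-4-methoxy-2H-pyran-2-one
Conditions: i-Pr3SiOTf, 2,6-lutidine, CH2Cl2, 0 °C → rt
Reagents that add atoms: triisopropylsilyl triflate, CC(C)[Si](OS(=O)(=O)C(F)(F)F)(C(C)C)C(C)C
Why: Silyl triflate/lutidine silylation of a hindered secondary alcohol; the bulky triisopropylsilyl group outlasts step 7 and, next to the triethylsilyl ether, biases the C2–C3 bond towards the O/O-anti rotamer in which C1 and C4 are gauche, as ring closure requires.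

**Step 6**
Reactants: 10 6-[(2R,3R,4R)-4,5-dimethyl-3-(triethylsilyloxy)-2-(triisopropylsilyloxy)hex-5-en-1-yl]-4-methoxy-2H-pyran-2-one
Product: 12 (2R,3R,4R,5R)-8-methoxy-3-(triethylsilyloxy)-2-(triisopropylsilyloxy)-11,12,13-trinoreremophila-7,9-diene, via bridged lactone 11 (not isolated)
Conditions: toluene (0.005 M), BHT (cat.), base-washed sealed tube, 200 °C
Reagents that add atoms: none
Why: Thermal intramolecular [4+2] addition of the pyranone diene (C7=C8–C9=C10) to the C5=C6 alkene gives the 2-oxabicyclo[2.2.2]octenone 11, which at this temperature loses CO2 by retro-[4+2] to leave the C7=C8(OMe)–C9=C10 diene; the closest known reaction type is the intramolecular Diels–Alder reaction of 2-pyranones bearing alkenyl side chains followed by decarboxylation. Ring A closes through the four-atom tether C1–C4 by formation of C5–C10 in a chair-like six-membered array, and ring B closes as the new cyclohexene of the cycloadduct by concurrent formation of C6–C7. The cage geometry holds C6 anti to C1 about the new C5–C10 bond, so the C5 methyl is axial on ring A in every transition state and the C5 configuration depends only on which chair the tether adopts. The favoured chair has C4–H, not C4–CH3, axial and turned towards the pyranone (C4–H nearly eclipsing C5=C6, least allylic strain), which puts the C4 methyl equatorial and cis to the C5 methyl; it is also the chair in which the two bulky vicinal silyl ethers are anti (diaxial) and not gauche, so C4 and the silyl groups work in the same direction. The tether enforces the regiochemistry, loss of CO2 makes the sequence irreversible, and the fully substituted C5 rules out aromatisation of the diene. High dilution, BHT and base-washed glass guard against intermolecular addition, radical polymerisation and acid hydrolysis of the dienol ether.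

**Step 7**
Reactants: 12 (2R,3R,4R,5R)-8-methoxy-3-(triethylsilyloxy)-2-(triisopropylsilyloxy)-11,12,13-trinoreremophila-7,9-diene
Product: 13 (2R,3R,4R,5R)-8-methoxy-2-(triisopropylsilyloxy)-11,12,13-trinoreremophila-7,9-dien-3-ol
Conditions: n-Bu4NF (1.1 equiv), THF, 0 °C
Reagents that add atoms: none
Why: Fluoride desilylation under non-acidic conditions, chosen because the methyl dienol ether would not survive acid; the triethylsilyl ether is cleaved much faster than the triisopropylsilyl ether, and the trans-diaxial O2/O3 geometry rules out silyl migration.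

**Step 8**
Reactants: 14 (S)-2-methylbutan-1-ol
Product: 15 (S)-2-methylbutanal
Conditions: TEMPO (cat.), KBr (cat.), NaOCl, NaHCO3, CH2Cl2/H2O, 0 °C
Reagents that add atoms: none
Why: Nitroxyl-catalysed hypochlorite (Anelli) oxidation of a primary alcohol, a fast, buffered, low-temperature procedure established for alpha-branched aldehydes of this type that does not racemise the alpha-stereocentre.

**Step 9**
Reactants: 15 (S)-2-methylbutanal; 16 triethyl 4-phosphonocrotonate (ethyl (E)-4-(diethoxyphosphoryl)but-2-enoate)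
Product: 18 ethyl (2E,4E,6S)-6-methylocta-2,4-dienoate, via lithiated phosphonate 17 (not isolated)
Conditions: 16, LiN(SiMe3)2, THF, −78 °C; then 15, −78 °C → rt
Reagents that add atoms: none
Why: Vinylogous Horner–Wadsworth–Emmons olefination in which the stabilised anion 17 adds to the aldehyde and expels phosphate to give the (2E,4E)-dienoate, the low temperature and non-nucleophilic base protecting the C6' stereocentre.

**Step 10**
Reactants: 18 ethyl (2E,4E,6S)-6-methylocta-2,4-dienoate
Product: 20 (2E,4E,6S)-6-methylocta-2,4-dienoic acid, via lithium carboxylate 19 (not isolated)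
Conditions: LiOH, THF/MeOH/H2O, rt; then 1 M HCl
Reagents that add atoms: lithium hydroxide, [Li+].[OH-]
Why: Saponification of a conjugated ethyl ester under mild conditions that neither isomerise the diene nor touch the remote stereocentre.

**Step 11**
Reactants: 13 (2R,3R,4R,5R)-8-methoxy-2-(triisopropylsilyloxy)-11,12,13-trinoreremophila-7,9-dien-3-ol; 20 (2E,4E,6S)-6-methylocta-2,4-dienoic acid
Product: 22 (2R,3R,4R,5R)-8-methoxy-2-(triisopropylsilyloxy)-11,12,13-trinoreremophila-7,9-dien-3-yl (2E,4E,6S)-6-methylocta-2,4-dienoate, via mixed anhydride 21 (not isolated)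
Conditions: 20, 2,4,6-Cl3C6H2COCl, Et3N, toluene, rt; then 13, DMAP, toluene, rt → 60 °C
Reagents that add atoms: none
Why: Yamaguchi esterification: DMAP attacks mixed anhydride 21 at the less hindered dienoyl carbonyl and the acylpyridinium ion acylates the hindered axial C3–OH, the basic medium being compatible with the dienol ether and the silyl ether.

**Step 12**
Reactants: 22 (2R,3R,4R,5R)-8-methoxy-2-(triisopropylsilyloxy)-11,12,13-trinoreremophila-7,9-dien-3-yl (2E,4E,6S)-6-methylocta-2,4-dienoate
Product: 24 (2R,3R,4R,5R,7R)-7-hydroxy-8-oxo-2-(triisopropylsilyloxy)-11,12,13-trinoreremophil-9-en-3-yl (2E,4E,6S)-6-methylocta-2,4-dienoate, via methoxy epoxide 23 (not isolated)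
Conditions: dimethyldioxirane (1.0 equiv), acetone/CH2Cl2, −78 → −40 °C; then oxalic acid (cat.), THF/H2O, 0 °C
Reagents that add atoms: dimethyldioxirane, CC1(C)OO1; water, O
Why: Rubottom-type oxidation: the electrophilic dioxirane epoxidises the most electron-rich double bond, the enol ether C7=C8 whose oxygen makes C7 nucleophilic, in preference to C9=C10 and the electron-poor dienoate, and mild aqueous acid opens 23 at C8 and expels methanol to leave the 7-hydroxy-9-en-8-one.

**Step 13**
Reactants: 24 (2R,3R,4R,5R,7R)-7-hydroxy-8-oxo-2-(triisopropylsilyloxy)-11,12,13-trinoreremophil-9-en-3-yl (2E,4E,6S)-6-methylocta-2,4-dienoate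
Product: 26 (2R,3R,4R,5S)-7-hydroxy-8-oxo-2-(triisopropylsilyloxy)-11,12,13-trinoreremophila-6,9-dien-3-yl (2E,4E,6S)-6-methylocta-2,4-dienoate, via 7,8-dione 25 (not isolated)
Conditions: Dess–Martin periodinane, CH2Cl2, 0 °C → rt
Reagents that add atoms: none
Why: Dess–Martin oxidation of an alpha-ketol to the 1,2-dione, which can enolise only towards C6 and should do so spontaneously to the hydrogen-bonded, cross-conjugated diosphenol.

**Step 14**
Reactants: 26 (2R,3R,4R,5S)-7-hydroxy-8-oxo-2-(triisopropylsilyloxy)-11,12,13-trinoreremophila-6,9-dien-3-yl (2E,4E,6S)-6-methylocta-2,4-dienoate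
Product: 27 septeremophilane G, (2R,3R,4R,5S)-2,7-dihydroxy-8-oxo-11,12,13-trinoreremophila-6,9-dien-3-yl (2E,4E,6S)-6-methylocta-2,4-dienoate
Conditions: 48% aq. HF, MeCN, 0 °C → rt
Reagents that add atoms: none
Why: Acidic fluoride cleavage of the last silyl ether under conditions that the dienoate ester and the diosphenol tolerate, with no acyl migration because O2 and O3 are trans-diaxial.

**Compound list**

1 | ethyl glyoxylate | CCOC(=O)C=O | starting material
2 | 2-methyl-2-butene | CC=C(C)C | starting material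
3 | ethyl (2R,3R)-2-hydroxy-3,4-dimethylpent-4-enoate | CCOC(=O)[C@H](O)[C@H](C)C(C)=C | intermediate
4 | ethyl (2R,3R)-3,4-dimethyl-2-(triethylsilyloxy)pent-4-enoate | CCOC(=O)[C@H](O[Si](CC)(CC)CC)[C@H](C)C(C)=C | intermediate
5 | 4-methoxy-6-methyl-2H-pyran-2-one | COC1=CC(=O)OC(C)=C1 | starting material
6 | 6-(lithiomethyl)-4-methoxy-2H-pyran-2-one | COC1=CC(=O)OC(C[Li])=C1 | intermediate
7 | lithium enolate of 8 (C1=C2–OLi, geometry not defined) | COC1=CC(=O)OC(C=C(O[Li])[C@H](O[Si](CC)(CC)CC)[C@H](C)C(C)=C)=C1 | intermediate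
8 | 6-[(3R,4R)-4,5-dimethyl-2-oxo-3-(triethylsilyloxy)hex-5-en-1-yl]-4-methoxy-2H-pyran-2-one | COC1=CC(=O)OC(CC(=O)[C@H](O[Si](CC)(CC)CC)[C@H](C)C(C)=C)=C1 | intermediate
9 | 6-[(2R,3R,4R)-2-hydroxy-4,5-dimethyl-3-(triethylsilyloxy)hex-5-en-1-yl]-4-methoxy-2H-pyran-2-one | COC1=CC(=O)OC(C[C@@H](O)[C@H](O[Si](CC)(CC)CC)[C@H](C)C(C)=C)=C1 | intermediate
10 | 6-[(2R,3R,4R)-4,5-dimethyl-3-(triethylsilyloxy)-2-(triisopropylsilyloxy)hex-5-en-1-yl]-4-methoxy-2H-pyran-2-one | COC1=CC(=O)OC(C[C@@H](O[Si](C(C)C)(C(C)C)C(C)C)[C@H](O[Si](CC)(CC)CC)[C@H](C)C(C)=C)=C1 | intermediate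
11 | bridged lactone: C10–O–C(=O)–C7 bridge across ring B, C8(OMe)=C9, new bonds C5–C10 and C6–C7, (2R,3R,4R,5R,7R,10R) | CC[Si](CC)(CC)O[C@H]1[C@H](O[Si](C(C)C)(C(C)C)C(C)C)C[C@]23OC(=O)[C@H](C[C@]2(C)[C@H]1C)C(OC)=C3 | intermediate
12 | (2R,3R,4R,5R)-8-methoxy-3-(triethylsilyloxy)-2-(triisopropylsilyloxy)-11,12,13-trinoreremophila-7,9-diene | CC[Si](CC)(CC)O[C@H]1[C@H](O[Si](C(C)C)(C(C)C)C(C)C)CC2=CC(OC)=CC[C@]2(C)[C@H]1C | intermediate
13 | (2R,3R,4R,5R)-8-methoxy-2-(triisopropylsilyloxy)-11,12,13-trinoreremophila-7,9-dien-3-ol | O[C@H]1[C@H](O[Si](C(C)C)(C(C)C)C(C)C)CC2=CC(OC)=CC[C@]2(C)[C@H]1C | intermediate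
14 | (S)-2-methylbutan-1-ol | CC[C@H](C)CO | starting material
15 | (S)-2-methylbutanal | CC[C@H](C)C=O | intermediate
16 | triethyl 4-phosphonocrotonate | CCOC(=O)/C=C/CP(=O)(OCC)OCC | starting material
17 | lithiated triethyl 4-phosphonocrotonate | CCOC(=O)/C=C/C([Li])P(=O)(OCC)OCC | intermediate
18 | ethyl (2E,4E,6S)-6-methylocta-2,4-dienoate | CC[C@H](C)/C=C/C=C/C(=O)OCC | intermediate
19 | lithium (2E,4E,6S)-6-methylocta-2,4-dienoate | CC[C@H](C)/C=C/C=C/C(=O)[O-].[Li+] | intermediate
20 | (2E,4E,6S)-6-methylocta-2,4-dienoic acid | CC[C@H](C)/C=C/C=C/C(=O)O | intermediate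
21 | (2E,4E,6S)-6-methylocta-2,4-dienoic 2,4,6-trichlorobenzoic anhydride | CC[C@H](C)/C=C/C=C/C(=O)OC(=O)c1c(Cl)cc(Cl)cc1Cl | intermediate
22 | C3 dienoate of 13 (8-methoxy-7,9-diene, C2–OTIPS) | CC[C@H](C)/C=C/C=C/C(=O)O[C@H]1[C@H](O[Si](C(C)C)(C(C)C)C(C)C)CC2=CC(OC)=CC[C@]2(C)[C@H]1C | intermediate
23 | 7,8-epoxy-8-methoxy-9-ene, epoxide anti to the C5 methyl | CC[C@H](C)/C=C/C=C/C(=O)O[C@H]1[C@H](O[Si](C(C)C)(C(C)C)C(C)C)CC2=C[C@]3(OC)O[C@@H]3C[C@]2(C)[C@H]1C | intermediate
24 | (7R)-7-hydroxy-9-en-8-one (C3 dienoate, C2–OTIPS) | CC[C@H](C)/C=C/C=C/C(=O)O[C@H]1[C@H](O[Si](C(C)C)(C(C)C)C(C)C)CC2=CC(=O)[C@H](O)C[C@]2(C)[C@H]1C | intermediate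
25 | 9-ene-7,8-dione (C3 dienoate, C2–OTIPS) | CC[C@H](C)/C=C/C=C/C(=O)O[C@H]1[C@H](O[Si](C(C)C)(C(C)C)C(C)C)CC2=CC(=O)C(=O)C[C@]2(C)[C@H]1C | intermediate
26 | 2-O-triisopropylsilyl septeremophilane G (diosphenol) | CC[C@H](C)/C=C/C=C/C(=O)O[C@H]1[C@H](O[Si](C(C)C)(C(C)C)C(C)C)CC2=CC(=O)C(O)=C[C@]2(C)[C@H]1C | intermediate
27 | septeremophilane G | CC[C@H](C)/C=C/C=C/C(=O)O[C@H]1[C@H](O)CC2=CC(=O)C(O)=C[C@]2(C)[C@H]1C | target

**Step count**

Total step count: 14. Longest linear sequence: 11 (steps 1–7 and 11–14). Steps 8–10 form the three-step side branch.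

**Steps most likely to fail**

1. **Step 6.**
 - What may go wrong: the cycloaddition may be too slow. The alkene is unactivated and 1,1-disubstituted, the methoxy group makes the pyranone a poorer acceptor, and C5–C10 joins two fully substituted carbons. Thermal degradation (loss of silanol across C1–C2, polymerisation) could then overtake ring closure. The syn-axial contact between the C3 silyloxy group and the C5 methyl may also erode the facial preference.
 - Fallback (sets out from 5 and 4, returns at 12): the diene is activated with a removable halogen, since 3-halo-2-pyranones are known to be distinctly more reactive, ambiphilic Diels–Alder dienes. NBS (MeCN, rt) converts 5 into 3-bromo-4-methoxy-6-methyl-2H-pyran-2-one F1. Deprotonation with LiN(i-Pr)2 and acylation with 4 as in step 3 gives the bromo ketone F2. NaBH4/CeCl3·7H2O then gives the (2R)-bromo alcohol F3, and i-Pr3SiOTf/2,6-lutidine the bromo bis-silyl ether F4. Heating F4 in toluene at a lower temperature (about 110–140 °C) should give the bridged bromolactone F5, which loses CO2 to the 7-bromo-8-methoxy-7,9-diene F6. Bromine–lithium exchange (t-BuLi, THF, −78 °C) and a MeOH quench replace Br by H and deliver 12.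

2. **Step 1.**
 - What may go wrong: with a trisubstituted alkene the anti/syn selectivity or the enantioselectivity may be low, and the glyoxylate may oligomerise faster than it reacts.
 - Fallback (sets out from 1 and 2, returns at 3): the syn adduct is made on purpose and C3 is then inverted. Binaphthol–titanium catalysts, which hold the aldehyde through one oxygen only, are known to favour syn adducts from trisubstituted alkenes. (S)-BINOL/TiCl2(Oi-Pr)2 (10 mol %), 4 Å molecular sieves, CH2Cl2, −30 °C should therefore give ethyl (2S,3R)-2-hydroxy-3,4-dimethylpent-4-enoate F7, in which C4 is already correct. Mitsunobu inversion (4-nitrobenzoic acid, PPh3, DIAD, THF), well precedented for alpha-hydroxy esters, gives ethyl (2R,3R)-3,4-dimethyl-2-(4-nitrobenzoyloxy)pent-4-enoate F8. K2CO3 in EtOH removes the nitrobenzoate and gives 3.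

3. **Step 3.**
 - What may go wrong: acyl transfer from the hindered ester to the delocalised anion may be slow. Self-condensation of the lithiated pyranone on warming, or enolisation of the ester with loss of C3 integrity, could then compete.
 - Fallback (sets out from 4, returns at 8): C1–C2 is formed at the aldehyde oxidation level, where addition is fast at −78 °C. i-Bu2AlH (1.05 equiv, CH2Cl2, −78 °C) gives (2R,3R)-3,4-dimethyl-2-(triethylsilyloxy)pent-4-enal F9. Addition of 6 (THF, −78 °C) gives the carbinol, expected mainly as the (2S) Felkin–Anh epimer F10. Dess–Martin oxidation of the epimer mixture converges on ketone 8, and C2 is then set as in step 4.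

**Further compounds**

F1 | step 6 | 3-bromo-4-methoxy-6-methyl-2H-pyran-2-one | COC1=C(Br)C(=O)OC(C)=C1
F2 | step 6 | 3-bromo-6-[(3R,4R)-4,5-dimethyl-2-oxo-3-(triethylsilyloxy)hex-5-en-1-yl]-4-methoxy-2H-pyran-2-one | COC1=C(Br)C(=O)OC(CC(=O)[C@H](O[Si](CC)(CC)CC)[C@H](C)C(C)=C)=C1
F3 | step 6 | 3-bromo-6-[(2R,3R,4R)-2-hydroxy-4,5-dimethyl-3-(triethylsilyloxy)hex-5-en-1-yl]-4-methoxy-2H-pyran-2-one | COC1=C(Br)C(=O)OC(C[C@@H](O)[C@H](O[Si](CC)(CC)CC)[C@H](C)C(C)=C)=C1
F4 | step 6 | 3-bromo-6-[(2R,3R,4R)-4,5-dimethyl-3-(triethylsilyloxy)-2-(triisopropylsilyloxy)hex-5-en-1-yl]-4-methoxy-2H-pyran-2-one | COC1=C(Br)C(=O)OC(C[C@@H](O[Si](C(C)C)(C(C)C)C(C)C)[C@H](O[Si](CC)(CC)CC)[C@H](C)C(C)=C)=C1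
F5 | step 6 | 7-bromo analogue of bridged lactone 11 | CC[Si](CC)(CC)O[C@H]1[C@H](O[Si](C(C)C)(C(C)C)C(C)C)C[C@]23OC(=O)[C@](Br)(C[C@]2(C)[C@H]1C)C(OC)=C3
F6 | step 6 | 7-bromo-8-methoxy-3-(triethylsilyloxy)-2-(triisopropylsilyloxy)-11,12,13-trinoreremophila-7,9-diene | CC[Si](CC)(CC)O[C@H]1[C@H](O[Si](C(C)C)(C(C)C)C(C)C)CC2=CC(OC)=C(Br)C[C@]2(C)[C@H]1C
F7 | step 1 | ethyl (2S,3R)-2-hydroxy-3,4-dimethylpent-4-enoate | CCOC(=O)[C@@H](O)[C@H](C)C(C)=C
F8 | step 1 | ethyl (2R,3R)-3,4-dimethyl-2-(4-nitrobenzoyloxy)pent-4-enoate | CCOC(=O)[C@H](OC(=O)c1ccc(cc1)[N+](=O)[O-])[C@H](C)C(C)=C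
F9 | step 3 | (2R,3R)-3,4-dimethyl-2-(triethylsilyloxy)pent-4-enal | O=C[C@H](O[Si](CC)(CC)CC)[C@H](C)C(C)=C
F10 | step 3 | 6-[(2S,3R,4R)-2-hydroxy-4,5-dimethyl-3-(triethylsilyloxy)hex-5-en-1-yl]-4-methoxy-2H-pyran-2-one | COC1=CC(=O)OC(C[C@H](O)[C@H](O[Si](CC)(CC)CC)[C@H](C)C(C)=C)=C1
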